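The route rests on disconnecting the spiro δ-lactone (ring atoms C7, C8, C9, C10, C20, O; ent-kaurane numbering) at the C9–C10 bond. C10 is flanked by the C1 acetoxy carbon and the C20 lactone methylene, so a tertiary C10 radical can be generated from a bromohydrin acetate whose C20 oxygen already carries the ring-C acyl group. In one operation this radical closes the lactone 6-endo onto C9 of the cyclohexenecarboxylate, and the resulting C8 radical closes ring D 5-exo onto a propargyl group at C13, creating C10, C9, C8 and both quaternary centres. The precursor, bromide 22, is a ring-A unit (from a silyloxydiene Diels–Alder reaction) esterified at C20 with (S)-5-propargylcyclohexenecarboxylic acid.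

Key step: step 13

Remark (numbering): atom labels follow ent-kaurane numbering of the target: C7 lactone carbonyl, C20 lactone CH2, C10 spiro carbon, C15 ketone, C16/C17 exo-methylene, C19 the CH2OH on C4, C6 the CH2OAc on C5.
Remark (assumption): in step 8 the (R)-oxazaborolidinium cation is assumed to expose the methacrolein face that leads to the (5R,6S) adduct 18; the enantiomeric catalyst is equally accessible.

Step 1
Reactants: 1 glutaraldehyde; 2 methyl 2-(dimethoxyphosphoryl)prop-2-enoate
Product: 4 methyl (5R)-5-formylcyclohex-1-ene-1-carboxylate, via Michael adduct 3 (not isolated)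
Conditions: 1 (50% aq., 3 equiv), (S)-2-[diphenyl(trimethylsilyloxy)methyl]pyrrolidine (10 mol %), PhCO2H (10 mol %), CH2Cl2, 0 °C; then LiCl, DBU, MeCN, 0 °C
Reagents that add atoms: none
Why: Enamine Michael addition of 1 to the doubly activated acrylate 2 should set C13 (the diarylprolinol silyl ether shields one enamine face), and intramolecular Horner–Wadsworth–Emmons olefination of the remote aldehyde (Masamune–Roush conditions) then closes the cyclohexene.

Step 2
Reactants: 4 methyl (5R)-5-formylcyclohex-1-ene-1-carboxylate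
Product: 6 methyl (5R)-5-(2-oxoethyl)cyclohex-1-ene-1-carboxylate, via enol ether 5 (not isolated)
Conditions: Ph3P(CH2OMe)Cl, KHMDS, THF, −78 → 0 °C; then 2 M HCl, THF, rt
Reagents that add atoms: (methoxymethyl)triphenylphosphonium chloride, COC[P+](c1ccccc1)(c1ccccc1)c1ccccc1.[Cl-]; water, O
Why: Wittig methoxymethylenation followed by enol ether hydrolysis should homologate the aldehyde by one carbon without touching the conjugated ester, and no stereocentre is formed (the α-formyl centre is carried through cold to avoid epimerisation).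

Step 3
Reactants: 6 methyl (5R)-5-(2-oxoethyl)cyclohex-1-ene-1-carboxylate
Product: 8 (5S)-5-(prop-2-yn-1-yl)cyclohex-1-ene-1-carboxylic acid, via alkyne ester 7 (not isolated)
Conditions: dimethyl (1-diazo-2-oxopropyl)phosphonate, K2CO3, MeOH, 0 °C → rt; then LiOH, H2O/THF, 40 °C; HCl work-up
Reagents that add atoms: dimethyl (1-diazo-2-oxopropyl)phosphonate, CC(=O)C(=[N+]=[N-])P(=O)(OC)OC; lithium hydroxide, [Li+].[OH-]
Why: Seyferth–Gilbert homologation in its Ohira–Bestmann form should convert the aldehyde into the terminal alkyne under mild carbonate conditions, and the methyl ester is then saponified in the same flask; no stereocentre is formed.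

Step 4
Reactants: 9 (2Z)-but-2-ene-1,4-diyl diacetate
Product: 11 2-oxoethyl acetate, via ozonide 10 (not isolated)
Conditions: O3, CH2Cl2, −78 °C; then Me2S, −78 °C → rt
Reagents that add atoms: ozone, [O-][O+]=O
Why: Ozonolysis with reductive work-up should cleave the symmetrical alkene into two molecules of the aldehyde; no stereocentre is involved.

Step 5
Reactants: 11 2-oxoethyl acetate; 12 but-3-en-2-one
Product: 13 2-hydroxy-3-methylidene-4-oxopentyl acetate (racemic)
Conditions: DABCO (20 mol %), THF, rt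
Reagents that add atoms: none
Why: Morita–Baylis–Hillman reaction of the enone with the reactive α-acyloxy aldehyde should give the allylic alcohol, whose racemic carbinol centre is erased in step 6.

Step 6
Reactants: 13 2-hydroxy-3-methylidene-4-oxopentyl acetate; 8 (5S)-5-(prop-2-yn-1-yl)cyclohex-1-ene-1-carboxylic acid
Product: 15 (2E)-4-acetoxy-2-acetylbut-2-en-1-yl (5S)-5-(prop-2-yn-1-yl)cyclohex-1-ene-1-carboxylate, via secondary ester 14 (not isolated)
Conditions: DCC, DMAP (10 mol %), CH2Cl2, 0 °C → rt; then DABCO (1 equiv), THF, 50 °C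
Reagents that add atoms: none
Why: Steglich esterification followed by amine-mediated SN2′/SN2 allylic transposition of the Morita–Baylis–Hillman ester should give the thermodynamically preferred (E)-2-(acyloxymethyl) enone with CH2OAc trans to the acetyl group; no stereocentre is formed.

Step 7
Reactants: 15 (2E)-4-acetoxy-2-acetylbut-2-en-1-yl (5S)-5-(prop-2-yn-1-yl)cyclohex-1-ene-1-carboxylate
Product: 16 (2E)-4-acetoxy-2-{1-[tri(propan-2-yl)silyloxy]ethenyl}but-2-en-1-yl (5S)-5-(prop-2-yn-1-yl)cyclohex-1-ene-1-carboxylate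
Conditions: TIPSOTf, Et3N, CH2Cl2, −78 → 0 °C
Reagents that add atoms: triisopropylsilyl trifluoromethanesulfonate, CC(C)[Si](C(C)C)(C(C)C)OS(=O)(=O)C(F)(F)F
Why: Soft enolisation of the methyl ketone (silyl triflate and amine) should give the 2-silyloxy diene with the (E) trisubstituted alkene retained, which places the CH2OAc group on the outside of the diene.

Step 8
Reactants: 16 (2E)-4-acetoxy-2-{1-[tri(propan-2-yl)silyloxy]ethenyl}but-2-en-1-yl (5S)-5-(prop-2-yn-1-yl)cyclohex-1-ene-1-carboxylate; 17 2-methylprop-2-enal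
Product: 18 {(5R,6S)-6-(acetoxymethyl)-5-formyl-5-methyl-2-[tri(propan-2-yl)silyloxy]cyclohex-1-en-1-yl}methyl (5S)-5-(prop-2-yn-1-yl)cyclohex-1-ene-1-carboxylate
Conditions: 17 (5 equiv), (R)-oxazaborolidinium triflimide [from (R)-2-(diphenylhydroxymethyl)pyrrolidine, tri(o-tolyl)boroxine and HNTf2] (20 mol %), CH2Cl2, −78 → −40 °C
Reagents that add atoms: none
Why: In this catalytic enantioselective Diels–Alder reaction the 2-silyloxy group and the terminal CH2OAc group both direct the quaternary carbon of 17 to the substituted diene terminus, the formyl-endo transition state should place CHO cis to CH2OAc (C4 and C5), and the chiral boron cation selects the enantioface.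

Step 9
Reactants: 18 {(5R,6S)-6-(acetoxymethyl)-5-formyl-5-methyl-2-[tri(propan-2-yl)silyloxy]cyclohex-1-en-1-yl}methyl (5S)-5-(prop-2-yn-1-yl)cyclohex-1-ene-1-carboxylate
Product: 19 [(1R,2S,3R)-2-(acetoxymethyl)-1-bromo-3-formyl-3-methyl-6-oxocyclohexyl]methyl (5S)-5-(prop-2-yn-1-yl)cyclohex-1-ene-1-carboxylate
Conditions: NBS, NaHCO3, THF, −78 → 0 °C
Reagents that add atoms: N-bromosuccinimide, O=C1CCC(=O)N1Br
Why: Electrophilic bromination of the silyl enol ether can occur only at its nucleophilic carbon C10 and should give the tertiary α-bromo ketone, with bromine entering anti to the C5 acetoxymethyl group (a centre that is destroyed in step 13).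

Step 10
Reactants: 19 [(1R,2S,3R)-2-(acetoxymethyl)-1-bromo-3-formyl-3-methyl-6-oxocyclohexyl]methyl (5S)-5-(prop-2-yn-1-yl)cyclohex-1-ene-1-carboxylate
Product: 20 [(1R,2S,3R,6S)-2-(acetoxymethyl)-1-bromo-6-hydroxy-3-(hydroxymethyl)-3-methylcyclohexyl]methyl (5S)-5-(prop-2-yn-1-yl)cyclohex-1-ene-1-carboxylate
Conditions: NaBH4, MeOH/THF, −40 °C; AcOH quench
Reagents that add atoms: none
Why: Borohydride reduction should convert the aldehyde into C19-OH and the ketone into the C1 alcohol, the latter by axial hydride delivery on the ring face opposite the C20, C19 and C6 substituents so that the equatorial (6S) alcohol trans to bromine is formed under substrate control.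

Step 11
Reactants: 20 [(1R,2S,3R,6S)-2-(acetoxymethyl)-1-bromo-6-hydroxy-3-(hydroxymethyl)-3-methylcyclohexyl]methyl (5S)-5-(prop-2-yn-1-yl)cyclohex-1-ene-1-carboxylate
Product: 21 [(1R,2S,3R,6S)-2-(acetoxymethyl)-1-bromo-3-{[tert-butyl(dimethyl)silyl]oxymethyl}-6-hydroxy-3-methylcyclohexyl]methyl (5S)-5-(prop-2-yn-1-yl)cyclohex-1-ene-1-carboxylate
Conditions: TBSCl, imidazole, CH2Cl2, 0 °C
Reagents that add atoms: tert-butyldimethylsilyl chloride, CC(C)(C)[Si](C)(C)Cl
Why: Silylation should be selective for the primary C19 alcohol over the hindered secondary C1 alcohol next to the quaternary C–Br carbon.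

Step 12
Reactants: 21 [(1R,2S,3R,6S)-2-(acetoxymethyl)-1-bromo-3-{[tert-butyl(dimethyl)silyl]oxymethyl}-6-hydroxy-3-methylcyclohexyl]methyl (5S)-5-(prop-2-yn-1-yl)cyclohex-1-ene-1-carboxylate
Product: 22 [(1R,2S,3R,6S)-6-acetoxy-2-(acetoxymethyl)-1-bromo-3-{[tert-butyl(dimethyl)silyl]oxymethyl}-3-methylcyclohexyl]methyl (5S)-5-(prop-2-yn-1-yl)cyclohex-1-ene-1-carboxylate
Conditions: Ac2O, pyridine, DMAP (cat.), CH2Cl2, rt
Reagents that add atoms: acetic anhydride, CC(=O)OC(C)=O
Why: DMAP-catalysed acetylation of the remaining secondary alcohol should install the C1 acetate of the target without disturbing the tertiary bromide.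

Step 13
Reactants: 22 [(1R,2S,3R,6S)-6-acetoxy-2-(acetoxymethyl)-1-bromo-3-{[tert-butyl(dimethyl)silyl]oxymethyl}-3-methylcyclohexyl]methyl (5S)-5-(prop-2-yn-1-yl)cyclohex-1-ene-1-carboxylate
Product: 23 1α,6-diacetoxy-19-(tert-butyldimethylsilyloxy)-15-methylidene-17-nor-6,7-seco-ent-kauran-7,20-olide
Conditions: Bu3SnH (1.3 equiv) and AIBN (0.2 equiv) by syringe pump over 10 h, PhH (2 mM), 80 °C
Reagents that add atoms: none
Why: The tributyltin radical abstracts bromine from 22 to give a nucleophilic tertiary C10 radical, which adds 6-endo-trig to the β-carbon C9 of the tethered cyclohexenecarboxylate and so closes the δ-lactone (5-exo attack at the fully substituted, polarity-mismatched α-carbon C8 is disfavoured); the tertiary α-acyl radical formed at C8 then cyclises 5-exo-dig onto the propargyl group of C13, closing ring D, and the vinyl radical is reduced by the stannane. The closest known reactions are stannane-mediated tandem 6-endo/5-exo-dig radical cyclisations to bicyclo[3.2.1]octanes and the Giese addition of the same kind of β-oxygenated tertiary C10 radical to acrylates. C10 should be set by attack on the ring-A face anti to the C1 acetoxy, C6 acetoxymethyl and axial C19 silyloxymethyl groups (C9 equatorial, C20 axial); C9 by a chair-like transition state that keeps the ring-C methylene C11 on the less substituted C1 side of ring A; and C8 by the tether, because the alkyne can reach C8 only from the ring-C face that carries the C13 side chain, which gives the cis-fused lactone. The step needs cyclisation to outrun hydrogen transfer to the C10 radical, whose ester tether must first adopt the s-cis form; this is secured by slow stannane addition at high dilution, and the 6-endo regiochemistry is secured by the substitution and polarity of the enoate.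

Step 14
Reactants: 23 1α,6-diacetoxy-19-(tert-butyldimethylsilyloxy)-15-methylidene-17-nor-6,7-seco-ent-kauran-7,20-olide
Product: 25 1α,6-diacetoxy-19-(tert-butyldimethylsilyloxy)-15-oxo-17-nor-6,7-seco-ent-kauran-7,20-olide, via ozonide 24 (not isolated)
Conditions: O3, CH2Cl2, −78 °C; then Me2S, −78 °C → rt
Reagents that add atoms: ozone, [O-][O+]=O
Why: Ozonolysis of the only alkene, the exocyclic 1,1-disubstituted C15 methylidene, should give the C15 ketone under neutral conditions that spare the β-keto lactone.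

Step 15
Reactants: 25 1α,6-diacetoxy-19-(tert-butyldimethylsilyloxy)-15-oxo-17-nor-6,7-seco-ent-kauran-7,20-olide
Product: 27 1α,6-diacetoxy-19-(tert-butyldimethylsilyloxy)-15-oxo-6,7-seco-ent-kaur-16-en-7,20-olide, via Mannich base 26 (not isolated)
Conditions: (CH2O)n, PhNHMe·CF3CO2H, THF, 65 °C
Reagents that add atoms: paraformaldehyde (as formaldehyde), C=O
Why: Mannich condensation and elimination with N-methylanilinium trifluoroacetate should methylenate C16, the only enolisable position of the ketone, under mildly acidic conditions that spare the acetates and the lactone.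

Step 16
Reactants: 27 1α,6-diacetoxy-19-(tert-butyldimethylsilyloxy)-15-oxo-6,7-seco-ent-kaur-16-en-7,20-olide
Product: 28 isodojaponin D
Conditions: HF·pyridine, THF/pyridine, 0 °C → rt
Reagents that add atoms: none
Why: Fluoride cleavage of the primary silyl ether (Si–F bond formation) under buffered conditions should free the C19 alcohol while leaving the acetates, the lactone and the enone intact.

Compound list
1 | glutaraldehyde (pentanedial) | O=CCCCC=O | starting material
2 | methyl 2-(dimethoxyphosphoryl)prop-2-enoate | C=C(C(=O)OC)P(=O)(OC)OC | starting material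
3 | methyl (4R)-2-(dimethoxyphosphoryl)-4-formyl-7-oxoheptanoate (C2 epimers) | COC(=O)C(C[C@H](C=O)CCC=O)P(=O)(OC)OC | intermediate
4 | methyl (5R)-5-formylcyclohex-1-ene-1-carboxylate | COC(=O)C1=CCC[C@@H](C=O)C1 | intermediate
5 | methyl (5R)-5-(2-methoxyethenyl)cyclohex-1-ene-1-carboxylate (E/Z) | COC(=O)C1=CCC[C@@H](C=COC)C1 | intermediate
6 | methyl (5R)-5-(2-oxoethyl)cyclohex-1-ene-1-carboxylate | COC(=O)C1=CCC[C@@H](CC=O)C1 | intermediate
7 | methyl (5S)-5-(prop-2-yn-1-yl)cyclohex-1-ene-1-carboxylate | COC(=O)C1=CCC[C@@H](CC#C)C1 | intermediate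
8 | (5S)-5-(prop-2-yn-1-yl)cyclohex-1-ene-1-carboxylic acid | OC(=O)C1=CCC[C@@H](CC#C)C1 | intermediate
9 | (2Z)-but-2-ene-1,4-diyl diacetate | CC(=O)OC/C=C\COC(C)=O | starting material
10 | 3,5-bis(acetoxymethyl)-1,2,4-trioxolane (ozonide) | CC(=O)OCC1OOC(COC(C)=O)O1 | intermediate
11 | 2-oxoethyl acetate | CC(=O)OCC=O | intermediate
12 | but-3-en-2-one | CC(=O)C=C | starting material
13 | 2-hydroxy-3-methylidene-4-oxopentyl acetate (racemic) | CC(=O)C(=C)C(O)COC(C)=O | intermediate
14 | 1-acetoxy-3-methylidene-4-oxopentan-2-yl (5S)-5-(prop-2-yn-1-yl)cyclohex-1-ene-1-carboxylate (both carbinol epimers) | CC(=O)C(=C)C(COC(C)=O)OC(=O)C1=CCC[C@@H](CC#C)C1 | intermediate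
15 | (2E)-4-acetoxy-2-acetylbut-2-en-1-yl (5S)-5-(prop-2-yn-1-yl)cyclohex-1-ene-1-carboxylate | CC(=O)/C(COC(=O)C1=CCC[C@@H](CC#C)C1)=C/COC(C)=O | intermediate
16 | (2E)-4-acetoxy-2-{1-[tri(propan-2-yl)silyloxy]ethenyl}but-2-en-1-yl (5S)-5-(prop-2-yn-1-yl)cyclohex-1-ene-1-carboxylate | C=C(O[Si](C(C)C)(C(C)C)C(C)C)/C(COC(=O)C1=CCC[C@@H](CC#C)C1)=C/COC(C)=O | intermediate
17 | 2-methylprop-2-enal | CC(=C)C=O | starting material
18 | {(5R,6S)-6-(acetoxymethyl)-5-formyl-5-methyl-2-[tri(propan-2-yl)silyloxy]cyclohex-1-en-1-yl}methyl (5S)-5-(prop-2-yn-1-yl)cyclohex-1-ene-1-carboxylate (formyl cis to acetoxymethyl) | C1(COC(=O)C2=CCC[C@@H](CC#C)C2)=C(O[Si](C(C)C)(C(C)C)C(C)C)CC[C@@](C)(C=O)[C@H]1COC(C)=O | intermediate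
19 | [(1R,2S,3R)-2-(acetoxymethyl)-1-bromo-3-formyl-3-methyl-6-oxocyclohexyl]methyl (5S)-5-(prop-2-yn-1-yl)cyclohex-1-ene-1-carboxylate (Br trans to acetoxymethyl) | Br[C@]1(COC(=O)C2=CCC[C@@H](CC#C)C2)C(=O)CC[C@@](C)(C=O)[C@H]1COC(C)=O | intermediate
20 | [(1R,2S,3R,6S)-2-(acetoxymethyl)-1-bromo-6-hydroxy-3-(hydroxymethyl)-3-methylcyclohexyl]methyl (5S)-5-(prop-2-yn-1-yl)cyclohex-1-ene-1-carboxylate | Br[C@]1(COC(=O)C2=CCC[C@@H](CC#C)C2)[C@@H](O)CC[C@@](C)(CO)[C@H]1COC(C)=O | intermediate
21 | [(1R,2S,3R,6S)-2-(acetoxymethyl)-1-bromo-3-{[tert-butyl(dimethyl)silyl]oxymethyl}-6-hydroxy-3-methylcyclohexyl]methyl (5S)-5-(prop-2-yn-1-yl)cyclohex-1-ene-1-carboxylate | Br[C@]1(COC(=O)C2=CCC[C@@H](CC#C)C2)[C@@H](O)CC[C@@](C)(CO[Si](C)(C)C(C)(C)C)[C@H]1COC(C)=O | intermediate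
22 | [(1R,2S,3R,6S)-6-acetoxy-2-(acetoxymethyl)-1-bromo-3-{[tert-butyl(dimethyl)silyl]oxymethyl}-3-methylcyclohexyl]methyl (5S)-5-(prop-2-yn-1-yl)cyclohex-1-ene-1-carboxylate (OAc, CH2OAc, CH2OTBS and the ester CH2 on one face; Br and C4-methyl on the other) | Br[C@]1(COC(=O)C2=CCC[C@@H](CC#C)C2)[C@@H](OC(C)=O)CC[C@@](C)(CO[Si](C)(C)C(C)(C)C)[C@H]1COC(C)=O | intermediate
23 | 1α,6-diacetoxy-19-(tert-butyldimethylsilyloxy)-15-methylidene-17-nor-6,7-seco-ent-kauran-7,20-olide | C1C(=C)[C@]23C[C@H]1CC[C@H]2[C@]1(COC3=O)[C@@H](OC(C)=O)CC[C@@](C)(CO[Si](C)(C)C(C)(C)C)[C@H]1COC(C)=O | intermediate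
24 | ozonide of 23 (spiro-1,2,4-trioxolane at C15) | C1C4(OOCO4)[C@]23C[C@H]1CC[C@H]2[C@]1(COC3=O)[C@@H](OC(C)=O)CC[C@@](C)(CO[Si](C)(C)C(C)(C)C)[C@H]1COC(C)=O | intermediate
25 | 1α,6-diacetoxy-19-(tert-butyldimethylsilyloxy)-15-oxo-17-nor-6,7-seco-ent-kauran-7,20-olide | C1C(=O)[C@]23C[C@H]1CC[C@H]2[C@]1(COC3=O)[C@@H](OC(C)=O)CC[C@@](C)(CO[Si](C)(C)C(C)(C)C)[C@H]1COC(C)=O | intermediate
26 | 16-[(N-methylanilino)methyl] derivative of 25 (Mannich base, C16 epimers) | CN(c4ccccc4)CC1C(=O)[C@]23C[C@H]1CC[C@H]2[C@]1(COC3=O)[C@@H](OC(C)=O)CC[C@@](C)(CO[Si](C)(C)C(C)(C)C)[C@H]1COC(C)=O | intermediate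
27 | 1α,6-diacetoxy-19-(tert-butyldimethylsilyloxy)-15-oxo-6,7-seco-ent-kaur-16-en-7,20-olide | C=C1C(=O)[C@]23C[C@H]1CC[C@H]2[C@]1(COC3=O)[C@@H](OC(C)=O)CC[C@@](C)(CO[Si](C)(C)C(C)(C)C)[C@H]1COC(C)=O | intermediate
28 | isodojaponin D (1α,6-diacetoxy-19-hydroxy-15-oxo-6,7-seco-ent-kaur-16-en-7,20-olide) | C=C1C(=O)[C@]23C[C@H]1CC[C@H]2[C@]1(COC3=O)[C@@H](OC(C)=O)CC[C@@](C)(CO)[C@H]1COC(C)=O | target

Total step count: 16. Longest linear sequence: 14 steps (steps 1–3, then 6–16).

Steps most likely to fail

Step 13. What may go wrong: hydrogen transfer to the tertiary C10 radical before the slow 6-endo closure through the ester tether, or to the C8 radical before the 5-exo-dig closure. The fallback is polar instead of radical; it sets out from 18 and returns at 23. Chemoselective reduction of the aldehyde of 18 (NaBH4, MeOH, −78 °C) would give the primary alcohol F1, and silylation (TBSCl, imidazole) the bis-silyl compound F2. An HNTf2-catalysed intramolecular Mukaiyama–Michael addition of the C10 silyl enol ether to the tethered enoate, with silyl transfer, would close the lactone through the same C9–C10 bond and give the silyl ketene acetal F3. Carbocyclisation of F3 onto the alkyne with a monovalent gold catalyst (Ph3PAuCl/AgBF4, CH2Cl2/MeOH, Conia-ene type, 5-exo-dig) would close ring D and give the C1 keto lactone F4. Borohydride reduction (axial delivery) would give the 1α-alcohol F5, and acetylation (Ac2O, DMAP) returns 23.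

Step 8. What may go wrong: erosion of facial (enantio) selectivity or of endo selectivity in the cycloaddition of the hindered diene. The fallback replaces catalyst control by substrate-based separation; it sets out from 16 and returns at 18. The cycloaddition would be run with the achiral Lewis acid Me2AlCl (CH2Cl2, −78 °C), which keeps the regio- and endo-selectivity. Because 16 already carries the C13 stereocentre, the two endo adducts are diastereomers: 18 is separated by preparative HPLC from its ring-A antipodal diastereomer F6, which is discarded.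

Step 10. What may go wrong: hydride delivery to the wrong face of the C1 ketone (Felkin–Anh attack anti to the C–Br bond competing with axial attack), or closure of the bromohydrin alkoxide to an epoxide. The fallback replaces substrate control by reagent control; it goes from 19 to 20 and makes no new compound. Corey–Bakshi–Shibata reduction with (R)-2-methyl-CBS-oxazaborolidine and BH3·SMe2 (THF, −30 °C) would differentiate the quaternary C10 flank from the C2 methylene flank, and the neutral borane conditions avoid a free alkoxide.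

Further compounds
F1 | step 13 | {(5R,6R)-6-(acetoxymethyl)-5-(hydroxymethyl)-5-methyl-2-[tri(propan-2-yl)silyloxy]cyclohex-1-en-1-yl}methyl (5S)-5-(prop-2-yn-1-yl)cyclohex-1-ene-1-carboxylate | C1(COC(=O)C2=CCC[C@@H](CC#C)C2)=C(O[Si](C(C)C)(C(C)C)C(C)C)CC[C@@](C)(CO)[C@H]1COC(C)=O
F2 | step 13 | 19-O-tert-butyldimethylsilyl ether of F1 | C1(COC(=O)C2=CCC[C@@H](CC#C)C2)=C(O[Si](C(C)C)(C(C)C)C(C)C)CC[C@@](C)(CO[Si](C)(C)C(C)(C)C)[C@H]1COC(C)=O
F3 | step 13 | spirolactone triisopropylsilyl ketene acetal (C1 ketone, C7=C8 ketene acetal, C13 propargyl) | C#CC[C@H]1CC2=C(O[Si](C(C)C)(C(C)C)C(C)C)OC[C@]3(C(=O)CC[C@@](C)(CO[Si](C)(C)C(C)(C)C)[C@H]3COC(C)=O)[C@@H]2CC1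
F4 | step 13 | 6-acetoxy-19-(tert-butyldimethylsilyloxy)-15-methylidene-1-oxo-17-nor-6,7-seco-ent-kauran-7,20-olide | C1C(=C)[C@]23C[C@H]1CC[C@H]2[C@]1(COC3=O)C(=O)CC[C@@](C)(CO[Si](C)(C)C(C)(C)C)[C@H]1COC(C)=O
F5 | step 13 | 6-acetoxy-19-(tert-butyldimethylsilyloxy)-1α-hydroxy-15-methylidene-17-nor-6,7-seco-ent-kauran-7,20-olide | C1C(=C)[C@]23C[C@H]1CC[C@H]2[C@]1(COC3=O)[C@@H](O)CC[C@@](C)(CO[Si](C)(C)C(C)(C)C)[C@H]1COC(C)=O
F6 | step 8 | (5S,6R)-ring-A diastereomer of 18 | C1(COC(=O)C2=CCC[C@@H](CC#C)C2)=C(O[Si](C(C)C)(C(C)C)C(C)C)CC[C@](C)(C=O)[C@@H]1COC(C)=O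
F0 | step 10 | none | none
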